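**Retrosynthetic overview**
- The C3–OH and the free ring B hydroquinone come last. The C2=C3 bond of a 5-hydroxy-6,7,8-trimethoxyflavone is epoxidised, and acid then turns the epoxide into the flavonol and removes the MOM groups in the same flask.
- The key disconnection is O1–C8a (C–O). Ring C is closed oxidatively from an open 1,3-diketone by joining its enol oxygen to the last C–H of ring A through a quinone monoketal. The phenol that triggers the oxidation stays as the 5-OH.
- The diketone comes from one Claisen condensation, the only C–C bond made, between 2'-hydroxy-3',4',5'-trimethoxyacetophenone and methyl 2,5-bis(methoxymethoxy)benzoate.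
- The 2'-OH (future 5-OH) is a C–O bond made by ketone-directed C–H oxygenation of 3',4',5'-trimethoxyacetophenone. The ester comes from methyl gentisate.
- Ring order: rings A and B are bought, and ring C is the only ring formed (step 4).

Assumption: the target SMILES has no stereocentre and no hindered axis, so the compound is achiral and needs no enantiocontrol. The transient stereocentres in two non-isolated intermediates are racemic and are erased.

**Step 1**
Reactants: 1 3',4',5'-trimethoxyacetophenone (1-(3,4,5-trimethoxyphenyl)ethan-1-one)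
Product: 3 1-(2-hydroxy-3,4,5-trimethoxyphenyl)ethan-1-one, via aryl trifluoroacetate 2 (not isolated)
Conditions: [RuCl2(p-cymene)]2 (2.5 mol %), K2S2O8 (1.5 equiv), TFA/TFAA 9:1, 80 °C, 6 h; then H2O, rt, 30 min
Reagents that add atoms: trifluoroacetic acid, OC(=O)C(F)(F)F (supplies the new phenol oxygen)
Why: Ketone-directed C–H oxygenation (carboxylate-assisted cyclometalation at divalent ruthenium, persulfate oxidation, C–O reductive elimination); the two aromatic C–H bonds of 1 are equivalent and both ortho to the carbonyl, so only one regioisomer can form, and TFAA keeps the product masked as the electron-poor ester 2 until water is added, which shields the oxidisable 4-methoxyphenol; no stereocentre.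

**Step 2**
Reactants: 4 methyl 2,5-dihydroxybenzoate (methyl gentisate)
Product: 5 methyl 2,5-bis(methoxymethoxy)benzoate
Conditions: NaH (2.5 equiv), MOMCl (2.5 equiv), DMF, 0 °C to rt, 3 h
Reagents that add atoms: chloromethyl methyl ether (MOMCl), COCCl
Why: Williamson-type O-alkylation (MOM protection); NaH deprotonates both phenols irreversibly, including the hydrogen-bonded 2-OH, and the acetals survive base and trivalent iodine yet fall in the acid of the last step; no stereocentre.

**Step 3**
Reactants: 3 1-(2-hydroxy-3,4,5-trimethoxyphenyl)ethan-1-one; 5 methyl 2,5-bis(methoxymethoxy)benzoate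
Product: 6 1-[2,5-bis(methoxymethoxy)phenyl]-3-(2-hydroxy-3,4,5-trimethoxyphenyl)propane-1,3-dione
Conditions: NaH (4 equiv), THF, reflux, 4 h; then 1 M HCl to pH 5, 0 °C
Reagents that add atoms: none
Why: Crossed Claisen condensation of the phenoxide/enolate dianion of 3 with a non-enolisable ester, driven by formation of the stabilised diketone enolate; the cold, mildly acidic quench avoids both MOM loss and cyclodehydration through the 2'-OH; no stereocentre.

**Step 4**
Reactants: 6 1-[2,5-bis(methoxymethoxy)phenyl]-3-(2-hydroxy-3,4,5-trimethoxyphenyl)propane-1,3-dione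
Product: 9 2-[2,5-bis(methoxymethoxy)phenyl]-5-hydroxy-6,7,8-trimethoxy-4H-chromen-4-one, via quinone monoketal 7 (not isolated), via dihydrochromenone adduct 8 (not isolated)
Conditions: PhI(OAc)2 (1.05 equiv), CH2Cl2/MeOH 9:1 (0.02 M), 0 °C, 15 min; then Et3N (3 equiv), 0 °C to rt, 2 h; 10 % aq citric acid wash
Reagents that add atoms: methanol, CO (becomes one of the two equivalent ketal methoxy groups of 7, one of which stays as the 8-OMe of 9)
Why: Proposed new method: a dearomatisation-triggered dehydrogenative C–H/O–H annulation that closes ring C at O1–C8a onto the free C–H of ring A while the chelated phenol is kept as the 5-OH; PhI(OAc)2 (trivalent iodine) oxidises the 4-methoxyphenol unit of 6 within minutes, far faster than it touches aryl ethers, MOM acetals or the hydrogen-bonded diketone enol, and methanol traps the cation at the methoxy-bearing para carbon to give the acyl quinone monoketal 7; the only C–H carbon of 7 is the beta carbon of both the dienone and the exocyclic acyl group, so once the oxidant is spent Et3N forms the diketone enolate and its distal oxygen adds in a six-membered mode (attack through carbon would need a four-membered ring) to give 8, which loses one ketal methanol and tautomerises to aromatic 9; an ortho-quinone monoketal formed by trapping at C3' would reach the same product by the same addition and vinylogous loss of methanol; adding base only after the oxidant is consumed prevents re-oxidation of 9 and iodonium ylide formation, and the methanol-poor dilute medium disfavours solvent or intermolecular addition; the closest known reaction types are the PhI(OAc)2/MeOH oxidation of 2-acyl-4-methoxyphenols to quinone monoketals and the conjugate addition of external sulfur, nitrogen and carbon nucleophiles to quinone monoketals with aromatising loss of methanol, neither of which has been shown with an enol oxygen or for building a chromone ring; the C8a stereocentre of 8 is racemic and is erased.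

**Step 5**
Reactants: 9 2-[2,5-bis(methoxymethoxy)phenyl]-5-hydroxy-6,7,8-trimethoxy-4H-chromen-4-one
Product: 12 2-(2,5-dihydroxyphenyl)-3,5-dihydroxy-6,7,8-trimethoxy-4H-chromen-4-one, via flavone epoxide 10 (not isolated), via bis-MOM flavonol 11 (not isolated)
Conditions: DMDO (0.07 M in acetone, 4 equiv), CH2Cl2, 0 °C to rt, 16 h; evaporate; then 2 M HCl in MeOH, 50 °C, 2 h, N2
Reagents that add atoms: dimethyldioxirane (DMDO), CC1(C)OO1
Why: Electrophilic epoxidation of the enol-ether-like C2=C3 bond followed by acid-induced isomerisation of the 2,3-epoxide to the 3-hydroxyflavone (the established flavone-to-flavonol conversion); the same methanolic acid solvolyses both MOM acetals, ring A has no free C–H and its 5-OH is tied up by chelation to C4=O, and the epoxide stereocentres are racemic and erased.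

**Compound list**
1 | 3',4',5'-trimethoxyacetophenone (1-(3,4,5-trimethoxyphenyl)ethan-1-one) | CC(=O)c1cc(OC)c(OC)c(OC)c1 | starting material
2 | 6-acetyl-2,3,4-trimethoxyphenyl trifluoroacetate | CC(=O)c1cc(OC)c(OC)c(OC)c1OC(=O)C(F)(F)F | intermediate (not isolated)
3 | 1-(2-hydroxy-3,4,5-trimethoxyphenyl)ethan-1-one | CC(=O)c1cc(OC)c(OC)c(OC)c1O | intermediate
4 | methyl 2,5-dihydroxybenzoate | COC(=O)c1cc(O)ccc1O | starting material
5 | methyl 2,5-bis(methoxymethoxy)benzoate | COCOc1ccc(OCOC)c(C(=O)OC)c1 | intermediate
6 | 1-[2,5-bis(methoxymethoxy)phenyl]-3-(2-hydroxy-3,4,5-trimethoxyphenyl)propane-1,3-dione | COCOc1ccc(OCOC)c(C(=O)CC(=O)c2cc(OC)c(OC)c(OC)c2O)c1 | intermediate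
7 | 1-[2,5-bis(methoxymethoxy)phenyl]-3-(3,3,4,5-tetramethoxy-6-oxocyclohexa-1,4-dien-1-yl)propane-1,3-dione | COCOc1ccc(OCOC)c(C(=O)CC(=O)C2=CC(OC)(OC)C(OC)=C(OC)C2=O)c1 | intermediate (not isolated)
8 | 2-[2,5-bis(methoxymethoxy)phenyl]-5-hydroxy-6,7,8,8-tetramethoxy-8,8a-dihydro-4H-chromen-4-one (racemic at C8a) | COCOc1ccc(OCOC)c(C2=CC(=O)C3=C(O)C(OC)=C(OC)C(OC)(OC)C3O2)c1 | intermediate (not isolated)
9 | 2-[2,5-bis(methoxymethoxy)phenyl]-5-hydroxy-6,7,8-trimethoxy-4H-chromen-4-one | COCOc1ccc(OCOC)c(-c2cc(=O)c3c(O)c(OC)c(OC)c(OC)c3o2)c1 | intermediate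
10 | 2,3-epoxide of 9: 1a-[2,5-bis(methoxymethoxy)phenyl]-6-hydroxy-3,4,5-trimethoxy-1a,7a-dihydro-7H-oxireno[b]chromen-7-one (racemic, cis-fused) | COCOc1ccc(OCOC)c(C23OC2C(=O)c2c(O)c(OC)c(OC)c(OC)c2O3)c1 | intermediate (not isolated)
11 | 2-[2,5-bis(methoxymethoxy)phenyl]-3,5-dihydroxy-6,7,8-trimethoxy-4H-chromen-4-one | COCOc1ccc(OCOC)c(-c2oc3c(OC)c(OC)c(OC)c(O)c3c(=O)c2O)c1 | intermediate (not isolated)
12 | 2-(2,5-dihydroxyphenyl)-3,5-dihydroxy-6,7,8-trimethoxy-4H-chromen-4-one (achiral) | COc1c(OC)c(O)c2c(=O)c(O)c(-c3cc(O)ccc3O)oc2c1OC | target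

**Step count**
- Total: 5 steps.
- Longest linear sequence: 4 steps (1 → 3 → 6 → 9 → 12). The branch 4 → 5 → 6 → 9 → 12 is equally long.

**Steps most likely to fail**

**Step 4 (the proposed new ring closure).**
- Risks: methanol or a second molecule may add to 7 instead of the enolate oxygen. Product 9 may be re-oxidised if it forms before the oxidant is spent. The aromatising loss of methanol may be slow.
- Fallback (known chemistry), setting out from 3 and coming back at 9: bromination of 3 at its only free ring position (NBS, MeCN, 0 °C) gives 1-(2-bromo-6-hydroxy-3,4,5-trimethoxyphenyl)ethan-1-one F2. The same NaH Claisen condensation with 5 gives 1-(2-bromo-6-hydroxy-3,4,5-trimethoxyphenyl)-3-[2,5-bis(methoxymethoxy)phenyl]propane-1,3-dione F3. A copper-catalysed intramolecular Ullmann-type O-arylation of the diketone enolate (CuI 10 mol %, 1,10-phenanthroline 20 mol %, K2CO3, DMF, 110 °C), the established chromone closure of 2-haloaryl 1,3-diketones, then forms the same O1–C8a bond and delivers 9.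

**Step 1 (C–H oxygenation of an electron-rich, flanked position).**
- Risks: slow metalation next to the 3-OMe group, and oxidative demethylation of the trimethoxyarene by persulfate in hot TFA.
- Fallback, setting out from 1 and coming back at 3: electrophilic ring bromination (NBS, MeCN, rt) gives 1-(2-bromo-3,4,5-trimethoxyphenyl)ethan-1-one F1. A copper-catalysed Ullmann-type hydroxylation (CuI 10 mol %, 1,10-phenanthroline 20 mol %, KOH 3 equiv, DMSO/H2O 1:1, 100 °C, then acidification) converts the C–Br bond into the phenol 3.

**Step 5 (C3 oxygenation beside a free 5-OH).**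
- Risks: the chelated carbonyl makes C2=C3 a poor partner for DMDO, and long exposure may oxidise the electron-rich rings.
- Fallback, setting out from 9 and coming back at 11, replaces electrophilic oxygen transfer by deprotonation: LiN(iPr)2 (3.3 equiv, THF, −78 °C) forms the 5-phenoxide and lithiates C3. B(OMe)3 followed by AcOH gives {2-[2,5-bis(methoxymethoxy)phenyl]-5-hydroxy-6,7,8-trimethoxy-4-oxo-4H-chromen-3-yl}boronic acid F4. 30 % H2O2 (0 °C to rt) oxidises the C–B bond to give 11, which is treated with HCl/MeOH as in the second stage of step 5.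

**Further compounds**
F1 | step 1 | 1-(2-bromo-3,4,5-trimethoxyphenyl)ethan-1-one | CC(=O)c1cc(OC)c(OC)c(OC)c1Br
F2 | step 4 | 1-(2-bromo-6-hydroxy-3,4,5-trimethoxyphenyl)ethan-1-one | CC(=O)c1c(Br)c(OC)c(OC)c(OC)c1O
F3 | step 4 | 1-(2-bromo-6-hydroxy-3,4,5-trimethoxyphenyl)-3-[2,5-bis(methoxymethoxy)phenyl]propane-1,3-dione | COCOc1ccc(OCOC)c(C(=O)CC(=O)c2c(Br)c(OC)c(OC)c(OC)c2O)c1
F4 | step 5 | {2-[2,5-bis(methoxymethoxy)phenyl]-5-hydroxy-6,7,8-trimethoxy-4-oxo-4H-chromen-3-yl}boronic acid | COCOc1ccc(OCOC)c(-c2oc3c(OC)c(OC)c(OC)c(O)c3c(=O)c2B(O)O)c1
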